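## The problem

The target **18** is (2S)-7,4'-dihydroxy-6,8,3'-triprenylflavanone: a chroman-4-one (rings A and C fused at C4a–C8a) with ring B on C2, a prenyl group on each carbon flanking the C7 hydroxyl, and a third prenyl group ortho to the 4'-hydroxyl. C2 is the only stereocentre, so no other centre can relay its configuration; a reagent or catalyst must set it and the later steps must not erode it. C2 is benzylic to an electron-rich ring and β to the C4 ketone, so base (and hot acid) opens ring C by retro-oxa-Michael cleavage of O1–C2 and recloses it without facial bias. The classical ring closure, O1 onto C2 of a chalcone, forms exactly this labile bond. The three trisubstituted alkenes rule out hydrogenolysis, electrophilic halogen and strong oxidants late in the route, and an ortho-prenylphenol cyclises to a 2,2-dimethylchroman in strong acid, so the phenol protecting groups must come off under mild protic acid. In ring A the C8 prenyl group sits between two substituted carbons, where direct C-alkylation of a phenol is unreliable. The enabling feature is that O1 of ring C joins the stereocentre C2 to the aromatic carbon C8a: arylating a C2 carbinol oxygen at C8a closes ring C while all four bonds at C2 stay intact.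

## Retrosynthesis

**18 from 16 (no skeletal bond cut).** The last operation only unmasks. The two phenols carry methoxymethyl ethers and C4 is an ethylene ketal, so all three masks are acetals and fall in one dilute-acid treatment, by way of the ketone **17**. Benzyl ethers would need hydrogenolysis, which the prenyl groups do not survive. Silyl ethers would need basic fluoride, which threatens C2. The forward step needs acid mild enough to leave the ortho-prenylphenols uncyclised.

**16 from 15 (cut O1–C8a).** Cutting O1–C2 instead leads to an oxa-Michael or substitution closure that makes a bond at the stereocentre. Cutting C2–C3 asks a ring-forming C–C reaction to create the stereocentre. The O1–C8a cut does neither: **15** is an open-chain (S)-benzylic alcohol with a bromide at C8a, and closure is an aryl etherification. The forward reaction must form the aryl C–O bond faster than the palladium alkoxide undergoes β-hydride elimination. It must run with C4 masked, because a free β-hydroxy ketone would undergo retro-aldol cleavage or dehydration under the carbonate base.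

**15 from 14 (cut C2–H).** The carbinol comes from enantioselective reduction of the aryl ketone **14**, whose C4 is already a dioxolane. The neighbouring option is to bring the carbinol in before the fragments are joined and ketalise afterwards. That would place an acid ketalisation next to an ionisable p-alkoxybenzylic C–O bond and three prenyl groups, with elimination to a chalcone as the likely outcome. Reducing after ketalisation avoids this, and **14** is achiral. The forward step needs reagent control that distinguishes aryl from CH2 and a hydride source that does not hydroborate alkenes.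

**14 from 8 and 12 (cut C2–C1').** A ring-B aryl Grignard reagent **13**, made from bromide **12**, acylates the Weinreb amide **8**. An aldol cut at C2–C3 would give a free aldol that must then be ketalised, which is the problem just avoided. A cut at C4–C4a would require a ring-A aryl metal next to the C8a bromide. The chosen cut divides the molecule into a seven-step ring-A piece and a two-step ring-B piece. The forward step needs mono-addition and no attack on the C8a bromide.

**8 from 5 via 7 and 6 (cut the two aryl–allyl bonds and the alkene carbons).** The amide **8** comes from ester **7**. The prenyl groups of **7** come from the allyl groups of **6** by cross-metathesis, and the allyl groups come from the diiodide **5** by Stille coupling. Direct coupling of prenyl metals tends to give linear and branched products; an allyl group has no such ambiguity. The iodides sit exactly on the two carbons ortho to oxygen. The forward coupling must consume both iodides, including the one flanked by bromine and OMOM, and leave the bromide untouched. Direct C-prenylation of a phenoxide would be shorter, but regiocontrol is poor at the position next to bromine.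

**5 from 1 via 4, 3 and 2.** The dioxolane of **5** is put on the β-keto ester **4**, which comes from methyl ketone **3** by Claisen condensation. Ketone **3** comes from phenol **2** by protection, and **2** from commercial **1** by iodination at both positions ortho to the hydroxyl. Ketalisation is placed here because the substrate has no alkene, no stereocentre and no β-leaving group. Compound **1** already carries the bromide at the future C8a and the acetyl group that becomes C4 and C3.

**12 from 9 via 10.** The ring-B prenyl group is attached by iodine–magnesium exchange of **10** (giving **11**) and copper-catalysed allylic substitution. The bromide para to oxygen is kept for the later Grignard reagent **13**. Commercial **9** supplies both halogens in the right places.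

## Roads not taken

**Alternative 1:** The cut is C2–C3. A diazomethyl ketone **A1**, with an O-benzyl ether linking rings A and B, would lose nitrogen to a chiral dirhodium carboxylate such as the Rh2(PTTL)4 antipode that gives the (2S) product, and the carbenoid would insert into a benzylic O–CH2 bond to give the tribromoflavanone **A2**. This closes ring C and sets C2 in one step.
- Merits: ring and stereocentre arise together in one catalytic step from an achiral precursor. The three bromines stand in for the prenyl groups, so no alkene is exposed to the carbenoid.
- Weak points: the ether oxygen lies five atoms from the carbenoid carbon and can intercept it as an oxonium ylide, whose benzyl shift diverts material into a five-membered ring. Acceptor-only carbenoids are the least enantioselective class for such insertions. After the key step, three aryl–prenyl bonds must be made on a formed flavanone, one at the flanked C8, with basic organometallic reagents that can open ring C and add to the ketone.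
- Comparison: this road is shorter to the flavanone core than the chosen plan. The chosen plan offers instead a predictable absolute configuration from an aryl ketone reduction, and it finishes all C–C bond formation before the base-sensitive ring exists.

**Alternative 2:** The cuts are C3–C4 and O1–C2. The salicylaldehyde **A3**, an orthoformate and a chiral phosphoric acid would give a C4-methoxy ortho-quinone methide. This would add the ring-B styrene **A4** in a hetero-Diels–Alder reaction to give the 4-methoxyflavan **A5**.
- Merits: this is the most convergent road. Two short fragments, already prenylated, are joined, and ring C and C2 are formed in one step.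
- Weak points: the cationic intermediate is generated by acid next to a free phenol with an ortho prenyl group, so internal capture to a dimethylchroman competes. The prenyl alkenes are rival electron-rich 2π partners for the styrene. C4 then has to be brought from the methyl ether to the ketone by hydrolysis and oxidation in the presence of three alkenes. The silyl ethers need fluoride, which is basic, on a finished flavanone.
- Comparison: on step count and convergence this road is better. The chosen plan confines acid to the last step and takes its enantiocontrol from a simple ketone reduction rather than from a cycloaddition whose chemo- and enantioselectivity must both hold in a substrate with four nucleophilic alkenes.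

**Alternative 3:** The cuts are C4a–C5 and C8a–C8, so ring A is built last. The silyloxydiene **A7**, carrying both prenyl groups, would add across the C4a–C8a double bond of the (S)-iodo-dihydropyranone **A6**. Loss of HI and dehydrogenation with a quinone oxidant would give the protected flavanone **A8**.
- Merits: C2 is set early in a small heterocycle. The ring-A substituents are placed by construction, which removes the aromatic substitution problem that costs the chosen plan four steps (1, 2, 5 and 6). The polarity of the diene matches the enone, since the diene terminus next to the silyloxy carbon bonds to C8a.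
- Weak points: **A7** is a 1,3-disubstituted 2-silyloxydiene that must be made geometrically pure. **A6** is a vinylogous ester and a weak dienophile. The aromatisation uses an oxidant that also dehydrogenates flavanones across C2–C3 and attacks benzylic and allylic positions of prenylarenes, so it threatens the stereocentre that the route was built to protect.
- Comparison: in its handling of ring-A regiochemistry this road is better. The chosen plan offers close precedent for every step and brings no oxidant near C2.

Key step: step 12

Remark: prenyl means 3-methylbut-2-en-1-yl, flavanone numbering (O1, C2, C3, C4, C4a, C5–C8, C8a, ring B primed) is used for all intermediates, and compounds 1 and 9 are taken to be catalogue chemicals.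

## Route

Step 1
Reactants: 1 1-(2-bromo-4-hydroxyphenyl)ethanone
Product: 2 1-(2-bromo-4-hydroxy-3,5-diiodophenyl)ethanone
Conditions: N-iodosuccinimide (2.2 equiv), p-TsOH·H2O (10 mol%), MeCN, rt
Reagents that add atoms: N-iodosuccinimide, O=C1CCC(=O)N1I
Why: Electrophilic aromatic iodination; the hydroxyl activates its two free ortho positions (para is blocked by the acetyl group), and the phenol ring reacts much faster than the enol of the methyl ketone.

Step 2
Reactants: 2 1-(2-bromo-4-hydroxy-3,5-diiodophenyl)ethanone
Product: 3 1-[2-bromo-3,5-diiodo-4-(methoxymethoxy)phenyl]ethanone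
Conditions: MOMCl (1.5 equiv), K2CO3 (2 equiv), acetone, 0 °C to rt
Reagents that add atoms: chloromethyl methyl ether, COCCl
Why: Williamson-type O-alkylation of the acidic diiodophenol by the α-chloro ether; the MOM acetal withstands the basic and organometallic steps that follow and leaves with the dioxolane at the end.

Step 3
Reactants: 3 1-[2-bromo-3,5-diiodo-4-(methoxymethoxy)phenyl]ethanone
Product: 4 methyl 3-[2-bromo-3,5-diiodo-4-(methoxymethoxy)phenyl]-3-oxopropanoate
Conditions: NaH (2.5 equiv), dimethyl carbonate (5 equiv), toluene, 80 °C; AcOH quench
Reagents that add atoms: dimethyl carbonate, COC(=O)OC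
Why: Crossed Claisen condensation of the methyl ketone enolate with dimethyl carbonate, driven by deprotonation of the β-keto ester product; aryl halides and the MOM ether are inert to NaH.

Step 4
Reactants: 4 methyl 3-[2-bromo-3,5-diiodo-4-(methoxymethoxy)phenyl]-3-oxopropanoate
Product: 5 methyl 2-{2-[2-bromo-3,5-diiodo-4-(methoxymethoxy)phenyl]-1,3-dioxolan-2-yl}acetate
Conditions: 1,2-bis(trimethylsilyloxy)ethane (3 equiv), TMSOTf (10 mol%), CH2Cl2, −78 to −20 °C; pyridine quench
Reagents that add atoms: 1,2-bis(trimethylsilyloxy)ethane, C[Si](C)(C)OCCO[Si](C)(C)C
Why: Noyori-type ketalisation by silyl transfer, made irreversible by formation of hexamethyldisiloxane; the substrate has no alkene, no stereocentre and no β-leaving group, and an aryl MOM ether tolerates catalytic TMSOTf at low temperature.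

Step 5
Reactants: 5 methyl 2-{2-[2-bromo-3,5-diiodo-4-(methoxymethoxy)phenyl]-1,3-dioxolan-2-yl}acetate
Product: 6 methyl 2-{2-[2-bromo-4-(methoxymethoxy)-3,5-di(prop-2-en-1-yl)phenyl]-1,3-dioxolan-2-yl}acetate
Conditions: allyltributylstannane (2.6 equiv), Pd(PPh3)4 (5 mol%), CuI (10 mol%), CsF (4 equiv), DMF, 45 °C
Reagents that add atoms: allyltributylstannane, C=CC[Sn](CCCC)(CCCC)CCCC
Why: Two-fold Stille coupling; zerovalent palladium with PPh3 inserts into C–I far faster than into C–Br, so the bromide at the future C8a survives, and copper and fluoride speed transmetalation at the iodide flanked by Br and OMOM. An allyl group is used because it cannot couple in a branched sense.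

Step 6
Reactants: 6 methyl 2-{2-[2-bromo-4-(methoxymethoxy)-3,5-di(prop-2-en-1-yl)phenyl]-1,3-dioxolan-2-yl}acetate
Product: 7 methyl 2-{2-[2-bromo-4-(methoxymethoxy)-3,5-bis(3-methylbut-2-en-1-yl)phenyl]-1,3-dioxolan-2-yl}acetate
Conditions: 2-methyl-2-butene (excess, co-solvent), second-generation Grubbs catalyst RuCl2(=CHPh)(PCy3)(H2IMes) (5 mol%), CH2Cl2, 40 °C
Reagents that add atoms: 2-methyl-2-butene, CC=C(C)C
Why: Olefin cross-metathesis turns each terminal allyl group into a prenyl group with loss of propene; the trisubstituted products re-enter metathesis only slowly, and the two meta-disposed allyl groups cannot ring-close.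

Step 7
Reactants: 7 methyl 2-{2-[2-bromo-4-(methoxymethoxy)-3,5-bis(3-methylbut-2-en-1-yl)phenyl]-1,3-dioxolan-2-yl}acetate
Product: 8 2-{2-[2-bromo-4-(methoxymethoxy)-3,5-bis(3-methylbut-2-en-1-yl)phenyl]-1,3-dioxolan-2-yl}-N-methoxy-N-methylacetamide
Conditions: MeNHOMe·HCl (2 equiv), i-PrMgCl (4 equiv), THF, −20 to 0 °C
Reagents that add atoms: N,O-dimethylhydroxylamine hydrochloride, CNOC.Cl
Why: Weinreb amide synthesis by aminolysis of the methyl ester with the chloromagnesium amide made in the flask; the ketal, the MOM ether and the unactivated aryl bromide are inert at this temperature.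

Step 8
Reactants: 9 4-bromo-2-iodophenol
Product: 10 4-bromo-2-iodo-1-(methoxymethoxy)benzene
Conditions: MOMCl (1.3 equiv), K2CO3 (2 equiv), acetone, 0 °C to rt
Reagents that add atoms: chloromethyl methyl ether, COCCl
Why: Williamson-type O-alkylation of the phenol; the MOM group later directs the halogen–metal exchange and matches the protecting group on ring A.

Step 9
Reactants: 10 4-bromo-2-iodo-1-(methoxymethoxy)benzene
Product: 12 4-bromo-1-(methoxymethoxy)-2-(3-methylbut-2-en-1-yl)benzene, via arylmagnesium chloride 11 (not isolated)
Conditions: i-PrMgCl·LiCl (1.1 equiv), THF, −20 °C; then Li2CuCl4 (5 mol%), prenyl bromide (1.3 equiv), −20 to 0 °C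
Reagents that add atoms: prenyl bromide (1-bromo-3-methylbut-2-ene), CC(C)=CCBr
Why: Iodine–magnesium exchange occurs only at the iodide ortho to the coordinating OMOM group and leaves the bromide. Copper-catalysed allylic substitution then attacks the unhindered primary carbon of prenyl bromide and gives the linear prenylarene.

Step 10
Reactants: 12 4-bromo-1-(methoxymethoxy)-2-(3-methylbut-2-en-1-yl)benzene; 8 2-{2-[2-bromo-4-(methoxymethoxy)-3,5-bis(3-methylbut-2-en-1-yl)phenyl]-1,3-dioxolan-2-yl}-N-methoxy-N-methylacetamide
Product: 14 2-{2-[2-bromo-4-(methoxymethoxy)-3,5-bis(3-methylbut-2-en-1-yl)phenyl]-1,3-dioxolan-2-yl}-1-[4-(methoxymethoxy)-3-(3-methylbut-2-en-1-yl)phenyl]ethanone, via arylmagnesium bromide 13 (not isolated)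
Conditions: 12, Mg turnings, THF, 40 °C; then 8, THF, 0 °C to rt; aq. NH4Cl
Reagents that add atoms: none
Why: Weinreb ketone synthesis; the aryl Grignard reagent adds once to give a chelated tetrahedral magnesium adduct that releases the ketone only on work-up. An aryl Grignard reagent does not exchange with the C8a bromide, and the ketal is stable to base.

Step 11
Reactants: 14 2-{2-[2-bromo-4-(methoxymethoxy)-3,5-bis(3-methylbut-2-en-1-yl)phenyl]-1,3-dioxolan-2-yl}-1-[4-(methoxymethoxy)-3-(3-methylbut-2-en-1-yl)phenyl]ethanone
Product: 15 (S)-2-{2-[2-bromo-4-(methoxymethoxy)-3,5-bis(3-methylbut-2-en-1-yl)phenyl]-1,3-dioxolan-2-yl}-1-[4-(methoxymethoxy)-3-(3-methylbut-2-en-1-yl)phenyl]ethanol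
Conditions: (R)-2-methyl-CBS-oxazaborolidine (20 mol%), catecholborane (1.8 equiv), toluene, −78 to −40 °C; MeOH, then aq. NaHCO3
Reagents that add atoms: none
Why: Corey–Bakshi–Shibata reduction; the ketone binds the catalyst boron on the side of the CH2 group with the aryl ring as the large substituent, and the (R)-catalyst delivers hydride to the Re face to give (S)-C2. Catecholborane is chosen because it does not hydroborate trisubstituted alkenes at this temperature.

Step 12
Reactants: 15 (S)-2-{2-[2-bromo-4-(methoxymethoxy)-3,5-bis(3-methylbut-2-en-1-yl)phenyl]-1,3-dioxolan-2-yl}-1-[4-(methoxymethoxy)-3-(3-methylbut-2-en-1-yl)phenyl]ethanol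
Product: 16 (S)-7,4'-bis(methoxymethoxy)-6,8,3'-triprenylflavanone ethylene ketal [(2S)-7-(methoxymethoxy)-2-[4-(methoxymethoxy)-3-prenylphenyl]-6,8-diprenylspiro[chromane-4,2'-[1,3]dioxolane]]
Conditions: Pd(OAc)2 (5 mol%), 2-(di-tert-butylphosphino)-1,1'-binaphthyl (6 mol%), Cs2CO3 (1.5 equiv), degassed toluene, 80 °C
Reagents that add atoms: none
Why: This is a palladium-catalysed intramolecular aryl etherification (Buchwald–Hartwig-type C–O coupling), whose closest precedent is the cyclisation of 2-bromoaryl-tethered secondary alcohols to 2-substituted chromans. Pd(OAc)2 is reduced in the flask to zerovalent palladium, which inserts into the C8a–Br bond; Cs2CO3 deprotonates the bound C2 hydroxyl to give a seven-membered aryl(alkoxo) palladacycle of divalent palladium, and C(sp2)–O reductive elimination closes the six-membered ring C and returns the catalyst. No stereocentre is created: the C2–O, C2–H and both C2–C bonds are never broken, so the (S) configuration from step 11 passes into 16 unchanged. The step needs reductive elimination to outrun β-hydride elimination of the benzylic alkoxide, which would return ketone 14 and a debrominated arene. The bulky, electron-rich di-tert-butylbiarylphosphine, the C8 prenyl group ortho to palladium and the gem-dialkoxy substitution at C4, which folds the chain towards the metal, all favour ring closure. The dioxolane also removes the base-labile β-hydroxy ketone, so retro-aldol cleavage and dehydration cannot compete, and MOM ethers and prenyl groups are inert to the carbonate base.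

Step 13
Reactants: 16 (S)-7,4'-bis(methoxymethoxy)-6,8,3'-triprenylflavanone ethylene ketal
Product: 18 (2S)-7,4'-dihydroxy-6,8,3'-triprenylflavanone, via bis-MOM flavanone 17 (not isolated)
Conditions: 3 M aq. HCl–MeOH (1:4), 45 °C
Reagents that add atoms: water, O
Why: Acid-catalysed acetal hydrolysis; the benzylic dioxolane ionises first to give 17, then the two aryl MOM ethers exchange with methanol. Dilute acid at moderate temperature is the usual way to unmask prenylated flavanones without cyclising ortho-prenylphenols or opening ring C.

## Compound list

1 | 1-(2-bromo-4-hydroxyphenyl)ethanone | CC(=O)c1ccc(O)cc1Br | starting material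
2 | 1-(2-bromo-4-hydroxy-3,5-diiodophenyl)ethanone | CC(=O)c1cc(I)c(O)c(I)c1Br | intermediate
3 | 1-[2-bromo-3,5-diiodo-4-(methoxymethoxy)phenyl]ethanone | CC(=O)c1cc(I)c(OCOC)c(I)c1Br | intermediate
4 | methyl 3-[2-bromo-3,5-diiodo-4-(methoxymethoxy)phenyl]-3-oxopropanoate | COC(=O)CC(=O)c1cc(I)c(OCOC)c(I)c1Br | intermediate
5 | methyl 2-{2-[2-bromo-3,5-diiodo-4-(methoxymethoxy)phenyl]-1,3-dioxolan-2-yl}acetate | COC(=O)CC1(OCCO1)c2cc(I)c(OCOC)c(I)c2Br | intermediate
6 | methyl 2-{2-[2-bromo-4-(methoxymethoxy)-3,5-di(prop-2-en-1-yl)phenyl]-1,3-dioxolan-2-yl}acetate | COC(=O)CC1(OCCO1)c2cc(CC=C)c(OCOC)c(CC=C)c2Br | intermediate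
7 | methyl 2-{2-[2-bromo-4-(methoxymethoxy)-3,5-bis(3-methylbut-2-en-1-yl)phenyl]-1,3-dioxolan-2-yl}acetate | COC(=O)CC1(OCCO1)c2cc(CC=C(C)C)c(OCOC)c(CC=C(C)C)c2Br | intermediate
8 | 2-{2-[2-bromo-4-(methoxymethoxy)-3,5-bis(3-methylbut-2-en-1-yl)phenyl]-1,3-dioxolan-2-yl}-N-methoxy-N-methylacetamide | CON(C)C(=O)CC1(OCCO1)c2cc(CC=C(C)C)c(OCOC)c(CC=C(C)C)c2Br | intermediate
9 | 4-bromo-2-iodophenol | Oc1ccc(Br)cc1I | starting material
10 | 4-bromo-2-iodo-1-(methoxymethoxy)benzene | COCOc1ccc(Br)cc1I | intermediate
11 | [5-bromo-2-(methoxymethoxy)phenyl]magnesium chloride | COCOc1ccc(Br)cc1[Mg]Cl | intermediate (not isolated)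
12 | 4-bromo-1-(methoxymethoxy)-2-(3-methylbut-2-en-1-yl)benzene | COCOc1ccc(Br)cc1CC=C(C)C | intermediate
13 | [4-(methoxymethoxy)-3-(3-methylbut-2-en-1-yl)phenyl]magnesium bromide | COCOc1ccc([Mg]Br)cc1CC=C(C)C | intermediate (not isolated)
14 | 2-{2-[2-bromo-4-(methoxymethoxy)-3,5-bis(3-methylbut-2-en-1-yl)phenyl]-1,3-dioxolan-2-yl}-1-[4-(methoxymethoxy)-3-(3-methylbut-2-en-1-yl)phenyl]ethanone | COCOc1ccc(C(=O)CC2(OCCO2)c3cc(CC=C(C)C)c(OCOC)c(CC=C(C)C)c3Br)cc1CC=C(C)C | intermediate
15 | (S)-2-{2-[2-bromo-4-(methoxymethoxy)-3,5-bis(3-methylbut-2-en-1-yl)phenyl]-1,3-dioxolan-2-yl}-1-[4-(methoxymethoxy)-3-(3-methylbut-2-en-1-yl)phenyl]ethanol | COCOc1ccc([C@@H](O)CC2(OCCO2)c3cc(CC=C(C)C)c(OCOC)c(CC=C(C)C)c3Br)cc1CC=C(C)C | intermediate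
16 | (S)-7,4'-bis(methoxymethoxy)-6,8,3'-triprenylflavanone ethylene ketal | COCOc1ccc([C@@H]2CC3(OCCO3)c4cc(CC=C(C)C)c(OCOC)c(CC=C(C)C)c4O2)cc1CC=C(C)C | intermediate
17 | (S)-7,4'-bis(methoxymethoxy)-6,8,3'-triprenylflavanone | COCOc1ccc([C@@H]2CC(=O)c3cc(CC=C(C)C)c(OCOC)c(CC=C(C)C)c3O2)cc1CC=C(C)C | intermediate (not isolated)
18 | (2S)-7,4'-dihydroxy-6,8,3'-triprenylflavanone | CC(C)=CCc1cc([C@@H]2CC(=O)c3cc(CC=C(C)C)c(O)c(CC=C(C)C)c3O2)ccc1O | target

## Step count and risks

Total: 13 steps. Longest linear sequence: 11 steps (steps 1–7 and 10–13, from 1). The ring-B branch is 2 steps (8 and 9, from 9).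

**Step 12 (key step).** The most likely failure is β-hydride elimination of the benzylic palladium alkoxide, which would lead to reduction of the C–Br bond and oxidation of the carbinol. If this elimination were reversible it could also erode the configuration at C2. Slow oxidative addition at the doubly flanked C8a bromide would favour both. Fallback: from 15 directly to 16 by copper-mediated Ullmann-type etherification (CuI, 3,4,7,8-tetramethyl-1,10-phenanthroline, Cs2CO3, toluene, 110 °C). Copper alkoxides do not readily undergo β-hydride elimination, and C–O bond formation follows a different elementary sequence. No new compound is made.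

**Step 11.** The risk is poor facial selectivity, because the CH2 group on the ketone carries a quaternary ketal carbon and is less clearly the small substituent. Lewis-acid opening of the β-keto ketal is a second concern. Fallback: from 14 to 15 by asymmetric transfer hydrogenation with RuCl(p-cymene)[(S,S)-TsDPEN] and sodium formate in water–CH2Cl2. This catalyst distinguishes aryl from alkyl by a CH–π contact rather than by size, and it works near neutral pH without boron. No new compound is made.

**Step 4.** The risk is slow ketalisation of a partly enolised ketone with an ortho bromine, with loss of the MOM ether if the reaction has to be warmed. Fallback: from 4, Dean–Stark ketalisation with ethylene glycol and p-TsOH in refluxing benzene, accepting full MOM cleavage, to give methyl 2-[2-(2-bromo-4-hydroxy-3,5-diiodophenyl)-1,3-dioxolan-2-yl]acetate F1. Re-protection with MOMCl and K2CO3 returns to 5. This is possible only because no alkene is present at this stage.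

**Step 5.** The risk is incomplete coupling or protodeiodination at the iodide between Br and OMOM, or loss of iodide-over-bromide selectivity once the first allyl group is in place. Fallback: from 1, a route without palladium or iodides:
- two-fold C-prenylation of the phenoxide with prenyl bromide in aqueous KOH gives 1-[2-bromo-4-hydroxy-3,5-bis(3-methylbut-2-en-1-yl)phenyl]ethanone F2;
- MOMCl and K2CO3 give 1-[2-bromo-4-(methoxymethoxy)-3,5-bis(3-methylbut-2-en-1-yl)phenyl]ethanone F3;
- NaH and dimethyl carbonate give methyl 3-[2-bromo-4-(methoxymethoxy)-3,5-bis(3-methylbut-2-en-1-yl)phenyl]-3-oxopropanoate F4;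
- silyl-transfer ketalisation as in step 4 returns to 7.

This path is shorter, but the alkylation next to bromine is expected to be inefficient and unselective, which is why it is not the first choice.

**Step 13.** The risk is acid-induced cyclisation of the ortho-prenylphenols as they are released, and partial loss of configuration by reversible opening of ring C. Fallback: from 16 in two stages. PPTS in wet acetone at rt removes only the dioxolane and gives 17, which is isolated. ZnBr2 and n-PrSH in CH2Cl2 at 0 °C then cleave the two MOM ethers by Lewis-acid activation and thiol capture, without protic acid, to give 18.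

## Further compounds

F0 | step 12 | none | none
F0 | step 11 | none | none
F1 | step 4 | methyl 2-[2-(2-bromo-4-hydroxy-3,5-diiodophenyl)-1,3-dioxolan-2-yl]acetate | COC(=O)CC1(OCCO1)c2cc(I)c(O)c(I)c2Br
F2 | step 5 | 1-[2-bromo-4-hydroxy-3,5-bis(3-methylbut-2-en-1-yl)phenyl]ethanone | CC(=O)c1cc(CC=C(C)C)c(O)c(CC=C(C)C)c1Br
F3 | step 5 | 1-[2-bromo-4-(methoxymethoxy)-3,5-bis(3-methylbut-2-en-1-yl)phenyl]ethanone | CC(=O)c1cc(CC=C(C)C)c(OCOC)c(CC=C(C)C)c1Br
F4 | step 5 | methyl 3-[2-bromo-4-(methoxymethoxy)-3,5-bis(3-methylbut-2-en-1-yl)phenyl]-3-oxopropanoate | COC(=O)CC(=O)c1cc(CC=C(C)C)c(OCOC)c(CC=C(C)C)c1Br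
F0 | step 13 | none | none
A1 | alternative 1 | 2-diazo-1-{3,5-dibromo-2-[(3-bromo-4-(methoxymethoxy)phenyl)methoxy]-4-(methoxymethoxy)phenyl}ethanone | COCOc1ccc(COc2c(Br)c(OCOC)c(Br)cc2C(=O)C=[N+]=[N-])cc1Br
A2 | alternative 1 | (S)-6,8,3'-tribromo-7,4'-bis(methoxymethoxy)flavanone | COCOc1ccc([C@@H]2CC(=O)c3cc(Br)c(OCOC)c(Br)c3O2)cc1Br
A3 | alternative 2 | 4-(tert-butyldimethylsilyloxy)-2-hydroxy-3,5-bis(3-methylbut-2-en-1-yl)benzaldehyde | O=Cc1cc(CC=C(C)C)c(O[Si](C)(C)C(C)(C)C)c(CC=C(C)C)c1O
A4 | alternative 2 | tert-butyl[4-ethenyl-2-(3-methylbut-2-en-1-yl)phenoxy]dimethylsilane | C=Cc1ccc(O[Si](C)(C)C(C)(C)C)c(CC=C(C)C)c1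
A5 | alternative 2 | (2S,4S)-7,4'-bis(tert-butyldimethylsilyloxy)-4-methoxy-6,8,3'-triprenylflavan | CC(C)=CCc1cc([C@@H]2C[C@H](OC)c3cc(CC=C(C)C)c(O[Si](C)(C)C(C)(C)C)c(CC=C(C)C)c3O2)ccc1O[Si](C)(C)C(C)(C)C
A6 | alternative 3 | (S)-5-iodo-2-[4-(methoxymethoxy)-3-(3-methylbut-2-en-1-yl)phenyl]-2,3-dihydro-4H-pyran-4-one | COCOc1ccc([C@@H]2CC(=O)C(I)=CO2)cc1CC=C(C)C
A7 | alternative 3 | tert-butyl[(2,10-dimethyl-7-methylideneundeca-2,5,9-trien-6-yl)oxy]dimethylsilane (2-silyloxy-1,3-diprenylbuta-1,3-diene) | C=C(CC=C(C)C)C(O[Si](C)(C)C(C)(C)C)=CCC=C(C)C
A8 | alternative 3 | (S)-7-(tert-butyldimethylsilyloxy)-4'-(methoxymethoxy)-6,8,3'-triprenylflavanone | CC(C)=CCc1cc([C@@H]2CC(=O)c3cc(CC=C(C)C)c(O[Si](C)(C)C(C)(C)C)c(CC=C(C)C)c3O2)ccc1OCOC
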